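The target's single carbinol, C5–OH, is traced back by one retrosynthetic oxidation to the C5 carbonyl of ene-dione 10 (chain numbered C1 at guaiacyl ring A to C7 at syringyl ring B). Compound 10 is assembled by two boron-templated condensations on acetylacetone. In one operation a ketoreductase reduces only C5 of 10, forming the C5–H bond and the single stereocentre (5R) and leaving C3 as the ketone. The step exploits the difference between the two carbonyls: C3 is a cinnamoyl ketone conjugated through C1=C2 with ring A, whereas C5 is an isolated dialkyl ketone carrying the flexible C6–C7 arm to ring B. Hydrogenation of C1=C2 then gives the target.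

Key step: step 4

Remark 1: the 1,3-diketones 5, 6 and 10 are drawn in the diketo form although they rest largely as hydrogen-bonded enols.
Remark 2: the boron chelates 3, 4, 8 and 9 are drawn as monomeric dibutoxyboron chelates; B–O–B-bridged forms of the same chelates are expected alongside and react in the same way.
Remark 3: C5 is R in both 11 and 12 (OH > C4 > C6 > H, because C3 carries the carbonyl oxygen in either compound), so the descriptor set in step 4 is the one the target requires.

Step 1
Reactants: 1 acetylacetone (pentane-2,4-dione); 2 syringaldehyde (4-hydroxy-3,5-dimethoxybenzaldehyde)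
Product: 5 (E)-6-(4-hydroxy-3,5-dimethoxyphenyl)hex-5-ene-2,4-dione, via acetylacetone boron chelate 3 (not isolated), via styryl boron chelate 4 (not isolated)
Conditions: 1 (3 equiv), B2O3, B(OBu)3, EtOAc, 70 °C; then 2, n-BuNH2 (cat., slow addition), 70 °C; then 0.5 M aq HCl, 60 °C
Reagents that add atoms: none
Why: Boron chelation of the 1,3-dicarbonyl unit (chelate 3) blocks the central methylene and leaves a terminal methyl as the nucleophile for the amine-catalysed Knoevenagel-type aldol condensation, the excess of 1 should hold the reaction at the mono-styryl stage, dehydration gives the conjugated E alkene under thermodynamic control, and warm dilute acid releases 5 from chelate 4.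

Step 2
Reactants: 5 (E)-6-(4-hydroxy-3,5-dimethoxyphenyl)hex-5-ene-2,4-dione
Product: 6 6-(4-hydroxy-3,5-dimethoxyphenyl)hexane-2,4-dione
Conditions: H2 (1 atm), 10% Pd/C, EtOAc, 23 °C, stopped after one equivalent of H2
Reagents that add atoms: none
Why: Catalytic hydrogenation over Pd/C should saturate the styryl C=C bond well before it attacks the hydrogen-bonded enolised 1,3-diketone or the arene, so that uptake of one equivalent of H2 gives the saturated diketone.

Step 3
Reactants: 6 6-(4-hydroxy-3,5-dimethoxyphenyl)hexane-2,4-dione; 7 vanillin (4-hydroxy-3-methoxybenzaldehyde)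
Product: 10 (1E)-7-(4-hydroxy-3,5-dimethoxyphenyl)-1-(4-hydroxy-3-methoxyphenyl)hept-1-ene-3,5-dione, via diketone boron chelate 8 (not isolated), via ene-dione boron chelate 9 (not isolated)
Conditions: B2O3, B(OBu)3, EtOAc, 70 °C; then 7 (1.0 equiv), n-BuNH2 (cat., slow addition), 70 °C; then 0.5 M aq HCl, 60 °C
Reagents that add atoms: none
Why: The same boron-templated aldol condensation is repeated on chelate 8, where the unhindered C1 methyl should react in preference to the C5 methylene (as in the preparation of dehydrogingerdione-type ene-diones from 2,4-alkanediones and vanillin), the free phenols are tolerated, the E alkene again follows from thermodynamic control, and acid hydrolysis of chelate 9 releases 10.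

Step 4
Reactants: 10 (1E)-7-(4-hydroxy-3,5-dimethoxyphenyl)-1-(4-hydroxy-3-methoxyphenyl)hept-1-ene-3,5-dione
Product: 11 (1E,5R)-5-hydroxy-7-(4-hydroxy-3,5-dimethoxyphenyl)-1-(4-hydroxy-3-methoxyphenyl)hept-1-en-3-one
Conditions: ketoreductase (purified, NADPH-dependent, selected from a panel for the 5R mono-alcohol), NADP+ (cat.), glucose dehydrogenase, D-glucose (1.5 equiv), 0.1 M KH2PO4/K2HPO4 buffer pH 6.8, 10 vol% DMSO, 30 °C
Reagents that add atoms: none
Why: The short-chain dehydrogenase/reductase binds the diketo tautomer of 10 (expected to be populated in buffered water and to exchange rapidly with the enol), transfers hydride from NADPH to C5 while its active-site tyrosine protonates the carbonyl oxygen, and glucose dehydrogenase with D-glucose returns NADP+ to NADPH so that the reduction is driven forward. The closest known reaction type is the ketoreductase mono-reduction of 1,3-diketones to β-hydroxy ketones, which parallels the biosynthetic reduction of gingerdione-type diketones to gingerols; no ring is formed. The C5 stereocentre is controlled by the enzyme pocket, which presents one carbonyl face to the cofactor, and because panels hold enzymes of both enantiopreferences the one delivering the 5R carbinol is picked by screening with chiral HPLC analysis. The step needs C5-over-C3 selectivity, arrest at the mono-alcohol and an untouched C1=C2 bond: C3 is a vinylogously deactivated cinnamoyl carbonyl on a rigid planar p-hydroxystyryl arm, C5 is the more electrophilic isolated ketone on a flexible arylethyl arm, and once C5 is reduced the remaining enone carbonyl should be a poor substrate. The near-neutral pH keeps the diketone and phenols un-ionised and protects the β-hydroxy enone from retro-aldol cleavage and dehydration, and purified enzyme excludes background alkene reduction by host enoate reductases.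

Step 5
Reactants: 11 (1E,5R)-5-hydroxy-7-(4-hydroxy-3,5-dimethoxyphenyl)-1-(4-hydroxy-3-methoxyphenyl)hept-1-en-3-one
Product: 12 (5R)-5-hydroxy-7-(4-hydroxy-3,5-dimethoxyphenyl)-1-(4-hydroxy-3-methoxyphenyl)heptan-3-one (CNP0151899.1, the target)
Conditions: H2 (1 atm), 5% Pd/C, EtOAc, 23 °C
Reagents that add atoms: none
Why: Heterogeneous hydrogenation over Pd/C under neutral conditions reduces the conjugated C1=C2 bond of the enone much faster than the C3 ketone or the arenes (the way dehydrogingerols are converted into gingerols), and the C5 stereocentre, which can be lost only through retro-aldol or elimination chemistry that neutral EtOAc does not promote, should be carried through unchanged.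

Compound list
1 | acetylacetone (pentane-2,4-dione) | CC(=O)CC(C)=O | starting material
2 | syringaldehyde (4-hydroxy-3,5-dimethoxybenzaldehyde) | COc1cc(C=O)cc(OC)c1O | starting material
3 | dibutoxyboron chelate of acetylacetone (2,2-dibutoxy-4,6-dimethyl-1,3,2-dioxaborinine chelate) | CC1=CC(C)=[O+][B-](OCCCC)(OCCCC)O1 | intermediate (not isolated)
4 | dibutoxyboron chelate of 5 (E-styryl chelate) | CC1=CC(/C=C/c2cc(OC)c(O)c(OC)c2)=[O+][B-](OCCCC)(OCCCC)O1 | intermediate (not isolated)
5 | (E)-6-(4-hydroxy-3,5-dimethoxyphenyl)hex-5-ene-2,4-dione | COc1cc(/C=C/C(=O)CC(C)=O)cc(OC)c1O | intermediate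
6 | 6-(4-hydroxy-3,5-dimethoxyphenyl)hexane-2,4-dione | COc1cc(CCC(=O)CC(C)=O)cc(OC)c1O | intermediate
7 | vanillin (4-hydroxy-3-methoxybenzaldehyde) | COc1cc(C=O)ccc1O | starting material
8 | dibutoxyboron chelate of 6 | CC1=CC(CCc2cc(OC)c(O)c(OC)c2)=[O+][B-](OCCCC)(OCCCC)O1 | intermediate (not isolated)
9 | dibutoxyboron chelate of 10 (E-styryl chelate) | COc1cc(/C=C/C2=CC(CCc3cc(OC)c(O)c(OC)c3)=[O+][B-](OCCCC)(OCCCC)O2)ccc1O | intermediate (not isolated)
10 | (1E)-7-(4-hydroxy-3,5-dimethoxyphenyl)-1-(4-hydroxy-3-methoxyphenyl)hept-1-ene-3,5-dione | COc1cc(/C=C/C(=O)CC(=O)CCc2cc(OC)c(O)c(OC)c2)ccc1O | intermediate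
11 | (1E,5R)-5-hydroxy-7-(4-hydroxy-3,5-dimethoxyphenyl)-1-(4-hydroxy-3-methoxyphenyl)hept-1-en-3-one | COc1cc(/C=C/C(=O)C[C@H](O)CCc2cc(OC)c(O)c(OC)c2)ccc1O | intermediate
12 | (5R)-5-hydroxy-7-(4-hydroxy-3,5-dimethoxyphenyl)-1-(4-hydroxy-3-methoxyphenyl)heptan-3-one | COc1cc(CCC(=O)C[C@H](O)CCc2cc(OC)c(O)c(OC)c2)ccc1O | target

Total step count: 5
Longest linear sequence: 5 steps (1 and 2 to 12; vanillin 7 enters at step 3)

Steps most likely to fail

Step 4. Hydride may be delivered to the wrong carbonyl or the wrong face, reduction may continue to the 3,5-diol, turnover may be slow because the substrate rests as its enol, or the alkene may be saturated by contaminating reductase activity. The fallback sets out from 7 and 2 and returns at 11; it makes the C5 stereocentre by a reagent-controlled aldol construction of the C4–C5 bond instead of a reduction.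
- Ketone partner: vanillin 7 is condensed with acetone (aq NaOH, Claisen–Schmidt) to (E)-4-(4-hydroxy-3-methoxyphenyl)but-3-en-2-one F1. Its phenol is silylated (TBSCl, imidazole, DMF) to the tert-butyldimethylsilyl ether F2.
- Aldehyde partner: syringaldehyde 2 is silylated in the same way to 4-(tert-butyldimethylsilyloxy)-3,5-dimethoxybenzaldehyde F3. A Wittig reaction with Ph3P=CHCHO (toluene, 80 °C) homologates it to (E)-3-[4-(tert-butyldimethylsilyloxy)-3,5-dimethoxyphenyl]prop-2-enal F4. Hydrogenation of the alkene (H2, Pd/C, EtOAc) gives 3-[4-(tert-butyldimethylsilyloxy)-3,5-dimethoxyphenyl]propanal F5.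
- Aldol and release: methyl ketone F2 is enolised with diisopinocampheylboron chloride (Ipc2BCl, Et3N, Et2O, 0 °C), F5 is added at −78 °C, and oxidative work-up (H2O2, pH 7 buffer) should give the bis-silyl ether of 11 F6. The antipode of the boron reagent is chosen for the 5R adduct, and enantiomeric purity is raised by crystallisation if required. TBAF buffered with AcOH in THF then removes both silyl groups to give 11.

Step 1. The condensation may run on to the bis-styryl product at the second methyl, or leak to the central methylene if chelation is incomplete, leaving a mixture that is hard to separate. The fallback sets out from 2 and returns at 6, bypassing 5, so no diketone with two reactive methyl groups ever meets the aldehyde. Syringaldehyde 2 is condensed with acetone (aq NaOH, Claisen–Schmidt) to (E)-4-(4-hydroxy-3,5-dimethoxyphenyl)but-3-en-2-one F7, which is hydrogenated (H2, Pd/C, EtOAc) to 4-(4-hydroxy-3,5-dimethoxyphenyl)butan-2-one F8. F8 is then acetylated at its methyl group by a crossed Claisen condensation with ethyl acetate (NaH, 3 equiv, THF, reflux; then aq HCl), the phenol riding through as its phenoxide, to give 6.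

Step 3. The condensation may stall, may occur in part at the C5 methylene, or the diketone may suffer retro-Claisen cleavage under amine and heat. The fallback sets out from 6 and 7 and returns at 10; it replaces the boron template by a kinetically controlled polyanion aldol followed by dehydration.
- Vanillin 7 is converted into its tetrahydropyranyl ether, 3-methoxy-4-(tetrahydro-2H-pyran-2-yloxy)benzaldehyde F9 (3,4-dihydro-2H-pyran, pyridinium p-toluenesulfonate, CH2Cl2).
- Diketone 6 is deprotonated three times (LiN(i-Pr)2, 3.1 equiv, THF, −78 to 0 °C), giving the phenoxide, the C3 enolate and the kinetically preferred C1 methyl carbanion. This polyanion should add through C1 to F9 at −78 °C to give the benzylic aldol 1-hydroxy-7-(4-hydroxy-3,5-dimethoxyphenyl)-1-[3-methoxy-4-(tetrahydro-2H-pyran-2-yloxy)phenyl]heptane-3,5-dione F10 (mixture of stereoisomers, of no consequence).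
- Aqueous HCl in THF at 50 °C then cleaves the acetal and dehydrates the benzylic carbinol to the conjugated E alkene, giving 10.

Further compounds
F1 | step 4 | (E)-4-(4-hydroxy-3-methoxyphenyl)but-3-en-2-one | COc1cc(/C=C/C(C)=O)ccc1O
F2 | step 4 | (E)-4-[4-(tert-butyldimethylsilyloxy)-3-methoxyphenyl]but-3-en-2-one | COc1cc(/C=C/C(C)=O)ccc1O[Si](C)(C)C(C)(C)C
F3 | step 4 | 4-(tert-butyldimethylsilyloxy)-3,5-dimethoxybenzaldehyde | COc1cc(C=O)cc(OC)c1O[Si](C)(C)C(C)(C)C
F4 | step 4 | (E)-3-[4-(tert-butyldimethylsilyloxy)-3,5-dimethoxyphenyl]prop-2-enal | COc1cc(/C=C/C=O)cc(OC)c1O[Si](C)(C)C(C)(C)C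
F5 | step 4 | 3-[4-(tert-butyldimethylsilyloxy)-3,5-dimethoxyphenyl]propanal | COc1cc(CCC=O)cc(OC)c1O[Si](C)(C)C(C)(C)C
F6 | step 4 | (1E,5R)-1-[4-(tert-butyldimethylsilyloxy)-3-methoxyphenyl]-7-[4-(tert-butyldimethylsilyloxy)-3,5-dimethoxyphenyl]-5-hydroxyhept-1-en-3-one | COc1cc(/C=C/C(=O)C[C@H](O)CCc2cc(OC)c(O[Si](C)(C)C(C)(C)C)c(OC)c2)ccc1O[Si](C)(C)C(C)(C)C
F7 | step 1 | (E)-4-(4-hydroxy-3,5-dimethoxyphenyl)but-3-en-2-one | COc1cc(/C=C/C(C)=O)cc(OC)c1O
F8 | step 1 | 4-(4-hydroxy-3,5-dimethoxyphenyl)butan-2-one | COc1cc(CCC(C)=O)cc(OC)c1O
F9 | step 3 | 3-methoxy-4-(tetrahydro-2H-pyran-2-yloxy)benzaldehyde (racemic acetal) | COc1cc(C=O)ccc1OC1CCCCO1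
F10 | step 3 | 1-hydroxy-7-(4-hydroxy-3,5-dimethoxyphenyl)-1-[3-methoxy-4-(tetrahydro-2H-pyran-2-yloxy)phenyl]heptane-3,5-dione (mixture of stereoisomers) | COc1cc(C(O)CC(=O)CC(=O)CCc2cc(OC)c(O)c(OC)c2)ccc1OC1CCCCO1
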